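**Retrosynthetic overview**

- Target 13 comes from pivalate 12 by methanolysis, and 12 from bromide 10 by Stille allylation at C5.
- Key disconnection: C3–C3a and C7a–O1 of the dihydrofuran ring of 10, leading back to 2-iodoanisole 9 and cis-oxirane 8. This is the only ring made; rings A and B and the eugenol ring are bought.
- Feature used: ring A is an anisole with O1 on C7a beside the methoxy carbon C7 and with C3 on the other neighbour C3a. This is the ipso/ortho pattern that a palladium/norbornene relay writes onto a 2-iodoanisole; the oxirane supplies C2 and C3 with both stereocentres.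
- Oxirane 8 comes from Z-alkene 7 (Mn-salen epoxidation), 7 from Z-allylic alcohol 5 and eugenol 6 (Mitsunobu), 5 from alkyne 4 (Lindlar), and 4 from iodide 2 and propargyl alcohol 3 (Sonogashira).
- An olefination through a 2-aryloxyethyl phosphonium ylide is not used, because such ylides expel aryloxide by β-elimination.

Key step: step 6

Remark: locants O1, C2, C3, C3a, C7 and C7a are those of the 2,3-dihydrobenzofuran core (ring A is its benzo ring, ring B the 2-aryl group); the target is read as the trans (2S,3R) isomer, and iodoarenes 1 and 9 are taken as purchasable.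

**Route**

Step 1
Reactants: 1 4-iodo-2-methoxyphenol
Product: 2 4-iodo-2-methoxyphenyl pivalate
Conditions: pivaloyl chloride, Et3N, DMAP (cat.), CH2Cl2, 0 °C to rt
Reagents that add atoms: pivaloyl chloride, CC(C)(C)C(=O)Cl
Why: DMAP-catalysed acylation of the phenol (nucleophilic acyl substitution) gives a pivalate that masks the phenol, makes ring B less electron-rich and resists the bases used later.

Step 2
Reactants: 2 4-iodo-2-methoxyphenyl pivalate; 3 propargyl alcohol
Product: 4 4-(3-hydroxyprop-1-ynyl)-2-methoxyphenyl pivalate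
Conditions: Pd(PPh3)2Cl2 (2 mol %), CuI (4 mol %), Et3N, THF, rt
Reagents that add atoms: none
Why: Sonogashira coupling of an aryl iodide with a terminal alkyne proceeds at room temperature and leaves the aryl pivalate and the free alcohol untouched.

Step 3
Reactants: 4 4-(3-hydroxyprop-1-ynyl)-2-methoxyphenyl pivalate
Product: 5 4-[(Z)-3-hydroxyprop-1-enyl]-2-methoxyphenyl pivalate
Conditions: H2 (1 atm), Pd/CaCO3 poisoned with Pb(OAc)2, quinoline, EtOAc, rt, stopped after 1 equiv H2
Reagents that add atoms: none
Why: Lindlar semihydrogenation delivers both hydrogens to the same face of the alkyne on the poisoned palladium surface, so the Z-alkene should result, and no other reducible group is present at this stage.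

Step 4
Reactants: 5 4-[(Z)-3-hydroxyprop-1-enyl]-2-methoxyphenyl pivalate; 6 eugenol
Product: 7 4-[(Z)-3-(4-allyl-2-methoxyphenoxy)prop-1-enyl]-2-methoxyphenyl pivalate
Conditions: PPh3, DIAD, THF, 0 °C to rt
Reagents that add atoms: none
Why: Mitsunobu etherification displaces the activated primary allylic oxygen by the phenoxide of eugenol in an SN2 step under neutral conditions, which should keep the Z geometry and the aryl pivalate.

Step 5
Reactants: 7 4-[(Z)-3-(4-allyl-2-methoxyphenoxy)prop-1-enyl]-2-methoxyphenyl pivalate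
Product: 8 (2S,3R)-2-[(4-allyl-2-methoxyphenoxy)methyl]-3-(3-methoxy-4-pivaloyloxyphenyl)oxirane (cis)
Conditions: (R,R)-[N,N'-bis(3,5-di-tert-butylsalicylidene)-1,2-cyclohexanediaminato]MnCl (5 mol %), 4-phenylpyridine N-oxide, aq. NaOCl (pH 11.3), CH2Cl2, 0 °C
Reagents that add atoms: sodium hypochlorite, [Na+].[O-]Cl
Why: Jacobsen–Katsuki epoxidation, in which the oxo-manganese salen complex transfers oxygen face-selectively to the aryl-conjugated cis-alkene and so sets both oxirane centres at once (3R at the benzylic carbon by analogy with cis-β-methylstyrene under the (R,R)-ligand, 2S following from the retained cis geometry), while the isolated terminal alkene reacts far more slowly.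

Step 6
Reactants: 8 (2S,3R)-2-[(4-allyl-2-methoxyphenoxy)methyl]-3-(3-methoxy-4-pivaloyloxyphenyl)oxirane; 9 4-bromo-1-iodo-2-methoxybenzene
Product: 10 (2S,3R)-3-[(4-allyl-2-methoxyphenoxy)methyl]-5-bromo-7-methoxy-2-(3-methoxy-4-pivaloyloxyphenyl)-2,3-dihydrobenzofuran (trans)
Conditions: Pd(OAc)2 (10 mol %), XPhos (20 mol %), potassium 5-norbornene-2-carboxylate (0.5 equiv), K2CO3 (2 equiv), NMP, 70 °C; 8 (1.0 equiv), 9 (1.3 equiv)
Reagents that add atoms: none
Why: Proposed new method: oxidative addition of the C–I bond of 9 to zerovalent palladium, norbornene insertion and carboxylate-assisted ortho C–H palladation should give the aryl–norbornyl palladacycle of divalent palladium, which opens the oxirane of 8 by back-side attack at C2 of the oxirane (the carbon that carries the aryloxymethyl arm) to give an alkoxide of tetravalent palladium, after which C(sp2)–C(sp3) reductive elimination forms C3–C3a, β-carbon elimination expels norbornene and the aryl palladium alkoxide forms C7a–O1. The closest known reaction type is the palladium/norbornene annulation of ortho-substituted aryl iodides with terminal epoxides to 2-substituted 2,3-dihydrobenzofurans, in which the oxirane is opened at its unsubstituted carbon, and the use of a 2,3-disubstituted aryl oxirane is the unproven extension. The dihydrofuran ring is closed in a [3+2] sense, the last event being C(aryl)–O reductive elimination from a six-membered oxapalladacycle of divalent palladium. No stereocentre is created here: C2 keeps its configuration because its C–O bond is never broken, and C3 is inverted once in the SN2-type opening and retained in the reductive elimination, so the cis (2S,3R)-oxirane should map onto the trans (2S,3R)-dihydrobenzofuran. The step needs attack at the non-benzylic oxirane carbon, C–I before C–Br, and etherification before Heck capture by the allyl group; what the substrates offer is a methylene-flanked carbon as the less encumbered of the two secondary sites for a very bulky palladacycle, a pivaloyloxy arene that disfavours benzylic ionisation and Meinwald rearrangement, an iodide that adds to palladium far faster than the unactivated bromide, an alkoxide held beside palladium, and the C7 methoxy group that blocks the second ortho position of ring A.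

Step 7
Reactants: 10 (2S,3R)-3-[(4-allyl-2-methoxyphenoxy)methyl]-5-bromo-7-methoxy-2-(3-methoxy-4-pivaloyloxyphenyl)-2,3-dihydrobenzofuran; 11 allyltributylstannane
Product: 12 (2S,3R)-5-allyl-3-[(4-allyl-2-methoxyphenoxy)methyl]-7-methoxy-2-(3-methoxy-4-pivaloyloxyphenyl)-2,3-dihydrobenzofuran (trans)
Conditions: Pd(PPh3)4 (5 mol %), toluene, 100 °C
Reagents that add atoms: none
Why: Stille coupling, in which zerovalent palladium adds to the aryl bromide, the allyl group is transferred from tin and reductive elimination gives the allylarene without touching the stereocentres, the pivalate or the aryl ethers.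

Step 8
Reactants: 12 (2S,3R)-5-allyl-3-[(4-allyl-2-methoxyphenoxy)methyl]-7-methoxy-2-(3-methoxy-4-pivaloyloxyphenyl)-2,3-dihydrobenzofuran
Product: 13 4-[(2S,3R)-5-allyl-3-[(4-allyl-2-methoxyphenoxy)methyl]-7-methoxy-2,3-dihydrobenzofuran-2-yl]-2-methoxyphenol (trans; CNP0138854.1)
Conditions: K2CO3 (1.5 equiv), MeOH/THF, rt; aq. NH4Cl work-up
Reagents that add atoms: none
Why: Methoxide-mediated transesterification (methanolysis) cleaves the aryl pivalate at room temperature, conditions that should be too mild to move the allyl double bonds or to open the benzylic C2–O1 bond.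

**Compound list**

1 | 4-iodo-2-methoxyphenol | COc1cc(I)ccc1O | starting material
2 | 4-iodo-2-methoxyphenyl pivalate | COc1cc(I)ccc1OC(=O)C(C)(C)C | intermediate
3 | propargyl alcohol | C#CCO | starting material
4 | 4-(3-hydroxyprop-1-ynyl)-2-methoxyphenyl pivalate | COc1cc(C#CCO)ccc1OC(=O)C(C)(C)C | intermediate
5 | 4-[(Z)-3-hydroxyprop-1-enyl]-2-methoxyphenyl pivalate | COc1cc(/C=C\CO)ccc1OC(=O)C(C)(C)C | intermediate
6 | eugenol (4-allyl-2-methoxyphenol) | C=CCc1ccc(O)c(OC)c1 | starting material
7 | 4-[(Z)-3-(4-allyl-2-methoxyphenoxy)prop-1-enyl]-2-methoxyphenyl pivalate | C=CCc1ccc(OC/C=C\c2ccc(OC(=O)C(C)(C)C)c(OC)c2)c(OC)c1 | intermediate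
8 | (2S,3R)-2-[(4-allyl-2-methoxyphenoxy)methyl]-3-(3-methoxy-4-pivaloyloxyphenyl)oxirane (cis) | C=CCc1ccc(OC[C@@H]2O[C@@H]2c2ccc(OC(=O)C(C)(C)C)c(OC)c2)c(OC)c1 | intermediate
9 | 4-bromo-1-iodo-2-methoxybenzene | COc1cc(Br)ccc1I | starting material
10 | (2S,3R)-3-[(4-allyl-2-methoxyphenoxy)methyl]-5-bromo-7-methoxy-2-(3-methoxy-4-pivaloyloxyphenyl)-2,3-dihydrobenzofuran (trans) | C=CCc1ccc(OC[C@H]2c3cc(Br)cc(OC)c3O[C@@H]2c2ccc(OC(=O)C(C)(C)C)c(OC)c2)c(OC)c1 | intermediate
11 | allyltributylstannane | C=CC[Sn](CCCC)(CCCC)CCCC | starting material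
12 | (2S,3R)-5-allyl-3-[(4-allyl-2-methoxyphenoxy)methyl]-7-methoxy-2-(3-methoxy-4-pivaloyloxyphenyl)-2,3-dihydrobenzofuran (trans) | C=CCc1ccc(OC[C@H]2c3cc(CC=C)cc(OC)c3O[C@@H]2c2ccc(OC(=O)C(C)(C)C)c(OC)c2)c(OC)c1 | intermediate
13 | 4-[(2S,3R)-5-allyl-3-[(4-allyl-2-methoxyphenoxy)methyl]-7-methoxy-2,3-dihydrobenzofuran-2-yl]-2-methoxyphenol (trans) | C=CCc1ccc(OC[C@H]2c3cc(CC=C)cc(OC)c3O[C@@H]2c2ccc(O)c(OC)c2)c(OC)c1 | target

**Step count and risks**

Total step count: 8. Longest linear sequence: 8 steps (1 to 13 through 2, 4, 5, 7, 8, 10 and 12).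

Steps most likely to fail:

1. Step 6. The benzylic oxirane carbon is the intrinsically more reactive SN2 site, so the palladacycle may open the oxirane there and give the 3-aryl regioisomer. It may also fail to add to an internal oxirane at all, leaving Meinwald isomerisation of 8 and self-coupling of 9 as the main courses.

   The fallback gives up the annulation and builds the dihydrofuran ring by the intramolecular rhodium-carbenoid C–H insertion that is established for 2-aryl-2,3-dihydrobenzofuran-3-carboxylates. It sets out from eugenol 6, which becomes ring A with its allyl group already in place.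
   - Iodination ortho to the hydroxyl (NIS, TsOH cat., MeCN, 0 °C) should give 4-allyl-2-iodo-6-methoxyphenol F1.
   - NaBH4 reduction of commercial 4-(tert-butyldimethylsilyloxy)-3-methoxybenzaldehyde gives [4-(tert-butyldimethylsilyloxy)-3-methoxyphenyl]methanol F2. Mitsunobu etherification of F1 with F2 (PPh3, DIAD, THF) should give 5-allyl-2-{[4-(tert-butyldimethylsilyloxy)-3-methoxyphenyl]methoxy}-1-iodo-3-methoxybenzene F3.
   - Coupling with methyl diazoacetate (Pd(PPh3)4, Ag2CO3, Et3N, toluene, rt) should give methyl 2-(5-allyl-2-{[4-(tert-butyldimethylsilyloxy)-3-methoxyphenyl]methoxy}-3-methoxyphenyl)-2-diazoacetate F4.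
   - Rh2(S-PTTL)4 (dirhodium tetrakis[N-phthaloyl-(S)-tert-leucinate]) or its mirror image, whichever sets C2 as S, should insert the carbene into the benzylic C–H bond in CH2Cl2 at low temperature. The expected product is the cis ester methyl (2S,3R)-5-allyl-2-[4-(tert-butyldimethylsilyloxy)-3-methoxyphenyl]-7-methoxy-2,3-dihydrobenzofuran-3-carboxylate F5.
   - DBU in toluene should epimerise C3 to the trans ester methyl (2S,3S)-5-allyl-2-[4-(tert-butyldimethylsilyloxy)-3-methoxyphenyl]-7-methoxy-2,3-dihydrobenzofuran-3-carboxylate F6.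
   - i-Bu2AlH (CH2Cl2, −78 °C) should give [(2S,3R)-5-allyl-2-[4-(tert-butyldimethylsilyloxy)-3-methoxyphenyl]-7-methoxy-2,3-dihydrobenzofuran-3-yl]methanol F7.
   - Mitsunobu etherification with a second portion of eugenol 6 should give (2S,3R)-5-allyl-3-[(4-allyl-2-methoxyphenoxy)methyl]-2-[4-(tert-butyldimethylsilyloxy)-3-methoxyphenyl]-7-methoxy-2,3-dihydrobenzofuran F8.
   - n-Bu4NF buffered with AcOH in THF removes the silyl group and comes back to the route at 13.

2. Step 5. The manganese-oxo species may discriminate the alkene faces incompletely, and the stepwise radical pathway may leak to the trans-oxirane.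

   The fallback moves the oxygen transfer to a stage where a bound allylic alkoxide directs it. It sets out from Z-allylic alcohol 5. Sharpless epoxidation (Ti(OiPr)4, L-(+)-diisopropyl tartrate, t-BuOOH, 4 Å molecular sieves, CH2Cl2, −20 °C) should give [(2S,3R)-3-(3-methoxy-4-pivaloyloxyphenyl)oxiran-2-yl]methanol F9 with retention of the cis geometry. Mitsunobu etherification of its primary hydroxyl with eugenol 6 (PPh3, DIAD, toluene) comes back to the route at 8.

3. Step 7. Oxidative addition to the electron-rich bromide may be slow, and at the temperature it needs, palladium hydride species may move the allyl double bonds into conjugation.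

   The fallback reverses the polarity of the coupling. It sets out from bromide 10. Miyaura borylation (B2pin2, Pd(dppf)Cl2, KOAc, dioxane, 80 °C) should give (2S,3R)-3-[(4-allyl-2-methoxyphenoxy)methyl]-7-methoxy-2-(3-methoxy-4-pivaloyloxyphenyl)-5-(4,4,5,5-tetramethyl-1,3,2-dioxaborolan-2-yl)-2,3-dihydrobenzofuran F10. Coupling of this boronate with allyl bromide (Pd(PPh3)4, CsF, THF, 60 °C) comes back to the route at 12.

Further compounds
F1 | step 6 | 4-allyl-2-iodo-6-methoxyphenol | C=CCc1cc(I)c(O)c(OC)c1
F2 | step 6 | [4-(tert-butyldimethylsilyloxy)-3-methoxyphenyl]methanol | COc1cc(CO)ccc1O[Si](C)(C)C(C)(C)C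
F3 | step 6 | 5-allyl-2-{[4-(tert-butyldimethylsilyloxy)-3-methoxyphenyl]methoxy}-1-iodo-3-methoxybenzene | C=CCc1cc(I)c(OCc2ccc(O[Si](C)(C)C(C)(C)C)c(OC)c2)c(OC)c1
F4 | step 6 | methyl 2-(5-allyl-2-{[4-(tert-butyldimethylsilyloxy)-3-methoxyphenyl]methoxy}-3-methoxyphenyl)-2-diazoacetate | C=CCc1cc(C(=[N+]=[N-])C(=O)OC)c(OCc2ccc(O[Si](C)(C)C(C)(C)C)c(OC)c2)c(OC)c1
F5 | step 6 | methyl (2S,3R)-5-allyl-2-[4-(tert-butyldimethylsilyloxy)-3-methoxyphenyl]-7-methoxy-2,3-dihydrobenzofuran-3-carboxylate (cis) | COC(=O)[C@@H]1c2cc(CC=C)cc(OC)c2O[C@@H]1c1ccc(O[Si](C)(C)C(C)(C)C)c(OC)c1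
F6 | step 6 | methyl (2S,3S)-5-allyl-2-[4-(tert-butyldimethylsilyloxy)-3-methoxyphenyl]-7-methoxy-2,3-dihydrobenzofuran-3-carboxylate (trans) | COC(=O)[C@H]1c2cc(CC=C)cc(OC)c2O[C@@H]1c1ccc(O[Si](C)(C)C(C)(C)C)c(OC)c1
F7 | step 6 | [(2S,3R)-5-allyl-2-[4-(tert-butyldimethylsilyloxy)-3-methoxyphenyl]-7-methoxy-2,3-dihydrobenzofuran-3-yl]methanol (trans) | OC[C@H]1c2cc(CC=C)cc(OC)c2O[C@@H]1c1ccc(O[Si](C)(C)C(C)(C)C)c(OC)c1
F8 | step 6 | (2S,3R)-5-allyl-3-[(4-allyl-2-methoxyphenoxy)methyl]-2-[4-(tert-butyldimethylsilyloxy)-3-methoxyphenyl]-7-methoxy-2,3-dihydrobenzofuran (trans) | C=CCc1ccc(OC[C@H]2c3cc(CC=C)cc(OC)c3O[C@@H]2c2ccc(O[Si](C)(C)C(C)(C)C)c(OC)c2)c(OC)c1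
F9 | step 5 | [(2S,3R)-3-(3-methoxy-4-pivaloyloxyphenyl)oxiran-2-yl]methanol (cis) | OC[C@@H]1O[C@@H]1c1ccc(OC(=O)C(C)(C)C)c(OC)c1
F10 | step 7 | (2S,3R)-3-[(4-allyl-2-methoxyphenoxy)methyl]-7-methoxy-2-(3-methoxy-4-pivaloyloxyphenyl)-5-(4,4,5,5-tetramethyl-1,3,2-dioxaborolan-2-yl)-2,3-dihydrobenzofuran (trans) | C=CCc1ccc(OC[C@H]2c3cc(B4OC(C)(C)C(C)(C)O4)cc(OC)c3O[C@@H]2c2ccc(OC(=O)C(C)(C)C)c(OC)c2)c(OC)c1
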